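**Strategy.** With eremophilane numbering (ring A = C1–C5, C10; ring B = C5–C10), ring B is disconnected at C5–C6 and C7–C8 by a Diels–Alder reaction between methyl vinyl ketone and an enantiopure ring-A diene, C5(Me)=C10–C9=C8(OEt). The C8 ketone of the target, carried as an enol ether, makes the quaternary C5 the nucleophilic diene terminus. One cycloaddition therefore closes ring B, creates the hindered C5 stereocentre anti to the C4 methyl, and places the acetyl precursor of the isopropenyl group on C7. C3 is set by CBS reduction; C4, C5, C10, C9 and C7 are relayed from it. The precursor is a monocyclic (E)-ethoxydienyl cyclohexene.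

Key step: step 7

Remark: bicyclic compounds carry eremophilane numbering (C14 on C5, C15 on C4, C11–C13 on C7); β is the face of the C5 methyl, α the opposite face.
Remark: the sense of the CBS reduction in step 3 is taken from the usual model with the alkene flank as the large group; compounds 1, 9, 11, 17 and 20 are taken as commercial.

Step 1
Reactants: 1 4-methoxy-3-methylphenol
Product: 2 4,4-dimethoxy-3-methylcyclohexa-2,5-dien-1-one
Conditions: PhI(OAc)2 (1.1 equiv), MeOH, 0 °C
Reagents that add atoms: methanol, CO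
Why: Hypervalent-iodine oxidative dearomatisation of a p-methoxyphenol, in which methanol traps the phenoxenium ion at the methoxy-bearing para carbon to give the quinone monoketal.

Step 2
Reactants: 2 4,4-dimethoxy-3-methylcyclohexa-2,5-dien-1-one
Product: 3 4,4-dimethoxy-3-methylcyclohex-2-en-1-one
Conditions: H2 (1 atm), RhCl(PPh3)3 (5 mol %), benzene, rt
Reagents that add atoms: none
Why: Homogeneous hydrogenation with Wilkinson's catalyst should reduce the 1,2-disubstituted enone alkene and leave the trisubstituted, methyl-bearing alkene next to the ketal untouched.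

Step 3
Reactants: 3 4,4-dimethoxy-3-methylcyclohex-2-en-1-one
Product: 5 (R)-4-hydroxy-2-methylcyclohex-2-en-1-one, via allylic alcohol ketal 4 (not isolated)
Conditions: (S)-Me-CBS (15 mol %), BH3·SMe2, THF, −20 °C; then 1 M HCl, THF, 0 °C
Reagents that add atoms: water, O
Why: Corey–Bakshi–Shibata reduction should set the carbinol centre (C3 of the target, the only stereocentre made by catalysis), and the allylic dimethyl ketal is hydrolysed in the acidic work-up, which transposes the enone so that its carbonyl becomes C10.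

Step 4
Reactants: 5 (R)-4-hydroxy-2-methylcyclohex-2-en-1-one
Product: 6 (R)-4-(tert-butyldimethylsilyloxy)-2-methylcyclohex-2-en-1-one
Conditions: TBSCl, imidazole, DMF, rt
Reagents that add atoms: tert-butyldimethylsilyl chloride, C[Si](C)(Cl)C(C)(C)C
Why: Standard silylation of a secondary alcohol, which gives the γ-silyloxy group needed to direct the cuprate addition and a C3 protecting group that lasts to step 12.

Step 5
Reactants: 6 (R)-4-(tert-butyldimethylsilyloxy)-2-methylcyclohex-2-en-1-one
Product: 8 (3R,4R)-4-(tert-butyldimethylsilyloxy)-2,3-dimethylcyclohex-1-en-1-yl trifluoromethanesulfonate, via lithium enolate 7 (not isolated)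
Conditions: Me2CuLi (from MeLi, CuI), Et2O, −78 to −40 °C; then PhNTf2, THF, −78 to 0 °C
Reagents that add atoms: lithium dimethylcuprate, [Li+].C[Cu-]C; N-phenylbis(trifluoromethanesulfonimide), O=S(=O)(N(c1ccccc1)S(=O)(=O)C(F)(F)F)C(F)(F)F
Why: Gilman conjugate addition should occur anti to the γ-silyloxy group and so set C4 trans to the C3 oxygen, and O-triflation of the regiodefined enolate fixes the tetrasubstituted C5=C10 alkene.

Step 6
Reactants: 8 (3R,4R)-4-(tert-butyldimethylsilyloxy)-2,3-dimethylcyclohex-1-en-1-yl trifluoromethanesulfonate; 9 (E)-2-(2-ethoxyethenyl)-4,4,5,5-tetramethyl-1,3,2-dioxaborolane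
Product: 10 tert-butyl({(1R,2R)-4-[(E)-2-ethoxyethenyl]-2,3-dimethylcyclohex-3-en-1-yl}oxy)dimethylsilane
Conditions: Pd(PPh3)4 (5 mol %), K3PO4, dioxane/H2O, 70 °C
Reagents that add atoms: none
Why: Suzuki–Miyaura coupling of an alkenyl triflate with an alkenyl boronate proceeds with retention of the E geometry and gives the 1-ethoxydiene C8(OEt)=C9–C10=C5.

Step 7
Reactants: 10 tert-butyl({(1R,2R)-4-[(E)-2-ethoxyethenyl]-2,3-dimethylcyclohex-3-en-1-yl}oxy)dimethylsilane; 11 methyl vinyl ketone (but-3-en-2-one)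
Product: 12 Diels–Alder adduct, 7α-acetyl-8α-ethoxy-3α-(tert-butyldimethylsilyloxy)-4β,5β-dimethyl-Δ9(10)-octalin (8α-ethoxy-3α-silyloxy-13-nor-eremophil-9-en-11-one)
Conditions: MVK (5 equiv), BHT (cat.), toluene, 110 °C, sealed tube
Reagents that add atoms: none
Why: Thermal normal-demand [4+2] cycloaddition (Diels–Alder) of the 1-alkoxydiene with methyl vinyl ketone, probably asynchronous with the C5–C6 bond forming ahead of C7–C8. The closest known reactions are Diels–Alder additions of 1-alkoxy- and 1-silyloxybutadienes to enones and of 2-methyl-1-vinylcyclohexenes that create angular methyl groups. Ring B, a six-membered carbocycle, is closed by suprafacial cycloaddition across the diene termini C5 and C8. C5 is set by approach of the dienophile to the diene face opposite the adjacent C4 methyl (1,2-induction from the allylic stereocentre), which puts the C5 methyl cis to the C4 methyl; C7 (acetyl α) and C8 (ethoxy α) follow from the endo transition state, and C8 is later lost as a ketone. The step needs regioselectivity (C6 to C5, C7 to C8), secured by the ethoxy donor on C8 and by the steric demand of the fully substituted C5, and face selectivity, secured by the C4 methyl; the inside methyl on C5 lowers the diene reactivity, hence the forcing conditions.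

Step 8
Reactants: 12 Diels–Alder adduct
Product: 13 8α-ethoxy-3α-(tert-butyldimethylsilyloxy)eremophila-9,11-diene (7α-isopropenyl)
Conditions: Zn, CH2Br2, TiCl4, THF/CH2Cl2, 0 °C to rt
Reagents that add atoms: dibromomethane, BrCBr
Why: Takai–Lombardo methylenation converts the methyl ketone into the isopropenyl group under non-basic conditions, so neither β-elimination of ethoxide nor epimerisation at C7 is expected.

Step 9
Reactants: 13 8α-ethoxy-3α-(tert-butyldimethylsilyloxy)eremophila-9,11-diene
Product: 14 3α-(tert-butyldimethylsilyloxy)eremophila-9,11-dien-8-one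
Conditions: DDQ (1.5 equiv), CH2Cl2/pH 7 buffer, rt
Reagents that add atoms: water, O
Why: DDQ abstracts hydride from the allylic ether carbon C8 (as in oxidative cleavage of prenyl-type ethers), and water converts the conjugated oxocarbenium ion through its hemiketal into the C8 enone with loss of ethanol.

Step 10
Reactants: 14 3α-(tert-butyldimethylsilyloxy)eremophila-9,11-dien-8-one
Product: 16 (3R,4R,5R,7S,9S,10R)-3-(tert-butyldimethylsilyloxy)-9-hydroxyeremophil-11-en-8-one, via lithium Δ8-enolate 15 (not isolated)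
Conditions: Li, NH3(l)/THF, t-BuOH (1.0 equiv), −78 °C; isoprene; NH3 evaporated; then (camphorsulfonyl)oxaziridine, THF, −78 to −20 °C
Reagents that add atoms: (camphorsulfonyl)oxaziridine, CC1(C)C2CCC13CS(=O)(=O)N4OC34C2
Why: Dissolving-metal reduction of the octalone protonates C10 axially to give the trans-decalin (10α-H, anti to the C5 methyl) and a regiospecific C8–C9 enolate, whose oxaziridine hydroxylation should occur on the α face because the β face of C9 is 1,3-diaxial to the C5 methyl, giving the equatorial 9α-hydroxyl.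

Step 11
Reactants: 16 (3R,4R,5R,7S,9S,10R)-3-(tert-butyldimethylsilyloxy)-9-hydroxyeremophil-11-en-8-one; 17 (E)-3-methylpent-2-enoic acid
Product: 18 (3R,4R,5R,7S,9S,10R)-3-(tert-butyldimethylsilyloxy)-9-[(E)-3-methylpent-2-enoyloxy]eremophil-11-en-8-one
Conditions: EDC·HCl, DMAP, CH2Cl2, 0 °C to rt
Reagents that add atoms: none
Why: Steglich esterification acylates the only free hydroxyl, the equatorial C9 alcohol, under mild conditions that should keep the E geometry of the β,β-disubstituted acrylate.

Step 12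
Reactants: 18 (3R,4R,5R,7S,9S,10R)-3-(tert-butyldimethylsilyloxy)-9-[(E)-3-methylpent-2-enoyloxy]eremophil-11-en-8-one
Product: 19 (3R,4R,5R,7S,9S,10R)-3-hydroxy-9-[(E)-3-methylpent-2-enoyloxy]eremophil-11-en-8-one
Conditions: HF·pyridine, pyridine/THF, 0 °C to rt
Reagents that add atoms: none
Why: Fluoride-mediated desilylation under buffered, non-basic conditions frees the C3 alcohol without acyl migration, epimerisation α to the ketone or conjugation of the isopropenyl group.

Step 13
Reactants: 19 (3R,4R,5R,7S,9S,10R)-3-hydroxy-9-[(E)-3-methylpent-2-enoyloxy]eremophil-11-en-8-one; 20 angelic acid ((Z)-2-methylbut-2-enoic acid)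
Product: 22 CNP0301161.1 (target), via angelic mixed anhydride 21 (not isolated)
Conditions: 20, 2,4,6-Cl3C6H2COCl, Et3N, toluene, rt; filter; then 19, 80 °C
Reagents that add atoms: none
Why: Yamaguchi-type mixed-anhydride acylation without DMAP is the established way to form angelates from hindered secondary alcohols without isomerisation to the tiglate.

**Compound list**

1 | 4-methoxy-3-methylphenol | COc1ccc(O)cc1C | starting material
2 | 4,4-dimethoxy-3-methylcyclohexa-2,5-dien-1-one | COC1(OC)C=CC(=O)C=C1C | intermediate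
3 | 4,4-dimethoxy-3-methylcyclohex-2-en-1-one | COC1(OC)CCC(=O)C=C1C | intermediate
4 | (R)-4,4-dimethoxy-3-methylcyclohex-2-en-1-ol | CC1=C[C@H](O)CCC1(OC)OC | intermediate
5 | (R)-4-hydroxy-2-methylcyclohex-2-en-1-one | O=C1C(C)=C[C@H](O)CC1 | intermediate
6 | (R)-4-(tert-butyldimethylsilyloxy)-2-methylcyclohex-2-en-1-one | O=C1C(C)=C[C@H](O[Si](C)(C)C(C)(C)C)CC1 | intermediate
7 | lithium (3R,4R)-4-(tert-butyldimethylsilyloxy)-2,3-dimethylcyclohex-1-en-1-olate | [Li+].[O-]C1=C(C)[C@@H](C)[C@H](O[Si](C)(C)C(C)(C)C)CC1 | intermediate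
8 | (3R,4R)-4-(tert-butyldimethylsilyloxy)-2,3-dimethylcyclohex-1-en-1-yl trifluoromethanesulfonate | O=S(=O)(OC1=C(C)[C@@H](C)[C@H](O[Si](C)(C)C(C)(C)C)CC1)C(F)(F)F | intermediate
9 | (E)-2-(2-ethoxyethenyl)-4,4,5,5-tetramethyl-1,3,2-dioxaborolane | CCO/C=C/B1OC(C)(C)C(C)(C)O1 | starting material
10 | tert-butyl({(1R,2R)-4-[(E)-2-ethoxyethenyl]-2,3-dimethylcyclohex-3-en-1-yl}oxy)dimethylsilane | CCO/C=C/C1=C(C)[C@@H](C)[C@H](O[Si](C)(C)C(C)(C)C)CC1 | intermediate
11 | methyl vinyl ketone | C=CC(C)=O | starting material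
12 | 7α-acetyl-8α-ethoxy-3α-(tert-butyldimethylsilyloxy)-4β,5β-dimethyl-Δ9(10)-octalin (7β-H, 8β-H) | CC(=O)[C@@H]1C[C@]2(C)[C@@H](C)[C@H](O[Si](C)(C)C(C)(C)C)CCC2=C[C@@H]1OCC | intermediate
13 | 8α-ethoxy-3α-(tert-butyldimethylsilyloxy)eremophila-9,11-diene (7α-isopropenyl) | C=C(C)[C@@H]1C[C@]2(C)[C@@H](C)[C@H](O[Si](C)(C)C(C)(C)C)CCC2=C[C@@H]1OCC | intermediate
14 | 3α-(tert-butyldimethylsilyloxy)eremophila-9,11-dien-8-one (7α-isopropenyl) | C=C(C)[C@@H]1C[C@]2(C)[C@@H](C)[C@H](O[Si](C)(C)C(C)(C)C)CCC2=CC1=O | intermediate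
15 | lithium 3α-(tert-butyldimethylsilyloxy)-10αH-eremophila-8,11-dien-8-olate | C=C(C)[C@@H]1C[C@]2(C)[C@@H](C)[C@H](O[Si](C)(C)C(C)(C)C)CC[C@H]2C=C1[O-].[Li+] | intermediate
16 | (3R,4R,5R,7S,9S,10R)-3-(tert-butyldimethylsilyloxy)-9-hydroxyeremophil-11-en-8-one (3α-OTBS, 9α-OH, 10α-H) | C=C(C)[C@@H]1C[C@]2(C)[C@@H](C)[C@H](O[Si](C)(C)C(C)(C)C)CC[C@H]2[C@H](O)C1=O | intermediate
17 | (E)-3-methylpent-2-enoic acid | CC/C(C)=C/C(=O)O | starting material
18 | (3R,4R,5R,7S,9S,10R)-3-(tert-butyldimethylsilyloxy)-9-[(E)-3-methylpent-2-enoyloxy]eremophil-11-en-8-one | C=C(C)[C@@H]1C[C@]2(C)[C@@H](C)[C@H](O[Si](C)(C)C(C)(C)C)CC[C@H]2[C@H](OC(=O)/C=C(\C)CC)C1=O | intermediate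
19 | (3R,4R,5R,7S,9S,10R)-3-hydroxy-9-[(E)-3-methylpent-2-enoyloxy]eremophil-11-en-8-one | C=C(C)[C@@H]1C[C@]2(C)[C@@H](C)[C@H](O)CC[C@H]2[C@H](OC(=O)/C=C(\C)CC)C1=O | intermediate
20 | angelic acid, (Z)-2-methylbut-2-enoic acid | C/C=C(/C)C(=O)O | starting material
21 | (Z)-2-methylbut-2-enoic 2,4,6-trichlorobenzoic anhydride | C/C=C(/C)C(=O)OC(=O)c1c(Cl)cc(Cl)cc1Cl | intermediate
22 | CNP0301161.1, (3R,4R,5R,7S,9S,10R)-3-[(Z)-2-methylbut-2-enoyloxy]-9-[(E)-3-methylpent-2-enoyloxy]eremophil-11-en-8-one | C=C(C)[C@@H]1C[C@]2(C)[C@@H](C)[C@H](OC(=O)/C(C)=C\C)CC[C@H]2[C@H](OC(=O)/C=C(\C)CC)C1=O | target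

**Step count.** Total: 13 steps. Longest linear sequence: 13 steps (1 to 22).

**Steps most likely to fail and fallbacks**

Step 7. The congested diene terminus C5 may react too slowly with methyl vinyl ketone, so that polymerisation of the enone or decomposition of the acid-sensitive enol ether wins. The fallback sets out from diene 10 and uses the far more reactive acryloyl chloride (CH2Cl2, 2,6-di-tert-butylpyridine, 0 °C to rt) to give the acid chloride adduct F1. Treatment with Me2CuLi at −78 °C converts this into the methyl ketone, and the route is rejoined at compound 12.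

Step 9. Hydride abstraction by DDQ at the secondary ether carbon may be slow, or dehydrogenation may occur elsewhere. The fallback carries the C8 oxygen as a silyl ether instead and sets out from diene 10. Mild hydrolysis (oxalic acid on wet silica) gives the β,γ-unsaturated aldehyde F2. TESOTf/Et3N gives the (E)-triethylsilyl dienol ether F3, of which only the E isomer is expected to undergo cycloaddition. Diels–Alder reaction with methyl vinyl ketone as in step 7 gives the silyloxy adduct F4, and Lombardo methylenation gives the isopropenyl compound F5. PPTS in methanol removes the allylic triethylsilyl group selectively to give the allylic alcohol F6, and MnO2 oxidation returns to the route at enone 14.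

Step 10. The one-flask reductive hydroxylation may suffer from sluggish oxygen transfer to the lithium enolate, enolate equilibration towards C7, or over-reduction. The fallback sets out from enone 14: Li/NH3 reduction followed by TMSCl/Et3N gives the isolable trimethylsilyl enol ether F7. Rubottom oxidation (dimethyldioxirane or one equivalent of buffered mCPBA at −20 °C, then citric acid) on the α face returns to the route at hydroxy ketone 16.

**Further compounds**

F1 | step 7 | 8α-ethoxy-3α-(tert-butyldimethylsilyloxy)-4β,5β-dimethyl-Δ9(10)-octalin-7α-carbonyl chloride | O=C(Cl)[C@@H]1C[C@]2(C)[C@@H](C)[C@H](O[Si](C)(C)C(C)(C)C)CCC2=C[C@@H]1OCC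
F2 | step 9 | 2-[(3R,4R)-4-(tert-butyldimethylsilyloxy)-2,3-dimethylcyclohex-1-en-1-yl]acetaldehyde | O=CCC1=C(C)[C@@H](C)[C@H](O[Si](C)(C)C(C)(C)C)CC1
F3 | step 9 | tert-butyldimethyl({(1R,2R)-2,3-dimethyl-4-[(E)-2-(triethylsilyloxy)ethenyl]cyclohex-3-en-1-yl}oxy)silane | CC[Si](CC)(CC)O/C=C/C1=C(C)[C@@H](C)[C@H](O[Si](C)(C)C(C)(C)C)CC1
F4 | step 9 | 7α-acetyl-8α-(triethylsilyloxy)-3α-(tert-butyldimethylsilyloxy)-4β,5β-dimethyl-Δ9(10)-octalin | CC(=O)[C@@H]1C[C@]2(C)[C@@H](C)[C@H](O[Si](C)(C)C(C)(C)C)CCC2=C[C@@H]1O[Si](CC)(CC)CC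
F5 | step 9 | 8α-(triethylsilyloxy)-3α-(tert-butyldimethylsilyloxy)eremophila-9,11-diene | C=C(C)[C@@H]1C[C@]2(C)[C@@H](C)[C@H](O[Si](C)(C)C(C)(C)C)CCC2=C[C@@H]1O[Si](CC)(CC)CC
F6 | step 9 | 3α-(tert-butyldimethylsilyloxy)eremophila-9,11-dien-8α-ol | C=C(C)[C@@H]1C[C@]2(C)[C@@H](C)[C@H](O[Si](C)(C)C(C)(C)C)CCC2=C[C@@H]1O
F7 | step 10 | 3α-(tert-butyldimethylsilyloxy)-8-(trimethylsilyloxy)-10αH-eremophila-8,11-diene | C=C(C)[C@@H]1C[C@]2(C)[C@@H](C)[C@H](O[Si](C)(C)C(C)(C)C)CC[C@H]2C=C1O[Si](C)(C)C
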